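The numbers in the tables come from a simulation for an exercise; noise was put on by code.

Compare cedar with alder: cedar carries 170 µM of impurity and alder 83 µM, yet at 60.0 s left-handed product reads 21.4% in cedar and 21.7% in alder.

| flask | left-handed substrate | right-handed substrate | reagent | free catalyst | impurity | remark |
|---|---|---|---|---|---|---|
| alder | 15 mM | 15 mM | 9 mM | 0.27 mM | 83 µM | the very flask that is asked about, followed so far |
| cedar | 15 mM | 15 mM | 9 mM | 0.27 mM | 170 µM | run made earlier |
| flask | 15 mM | 15 mM | 9.00 mM | 0.27 mM | 83 µM |  |

| run | time / s | left-handed product / % | left-handed substrate / % |
|---|---|---|---|
| alder | 10.0 | 18.5 | 31.0 |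
| alder | 15.0 | 20.0 | 29.9 |
| alder | 30.0 | 20.5 | 28.8 |
| alder | 40.0 | 21.7 | 28.8 |
| alder | 60.0 | 21.7 | 28.7 |
| cedar | 10.0 | 15.6 | 34.6 |
| cedar | 20.0 | 18.4 | 31.0 |
| cedar | 40.0 | 20.7 | 29.6 |
| cedar | 60.0 | 21.4 | 28.8 |
| cedar | 80.0 | 20.9 | 28.5 |

(each reading ± 0.3 percentage points)

- apparent order in reagent when 20% of the left-handed substrate and right-handed substrate together are converted (percent change of the rate of making left-handed product for one percent more reagent charged)
- apparent order in free catalyst when 20% of the left-handed substrate and right-handed substrate together are converted (percent change of the rate of making left-handed product for one percent more free catalyst charged)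
- factor on the rate of making left-handed product when 20% of the left-handed substrate and right-handed substrate together are converted if free catalyst is charged twice over

- free catalyst is single-handed; left-handed substrate and right-handed substrate are mirror images of each other, charged as a racemate, each of them at the stated concentration
- what was read earlier has a scatter of 0.3 percentage points, one standard deviation
- steps that have been proposed: reagent + free catalyst + right-handed substrate -> free catalyst + right-handed product; reagent + free catalyst + left-handed substrate -> free catalyst + left-handed product; reagent <-> dormant form; free catalyst + impurity -> spent catalyst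
- no earlier run changes the charge of free catalyst; that part of a forecast is a guess
- no earlier run changes the charge of reagent; that part of a forecast is a guess

Read reagent as the limiting reagent: its charge is 30.0% of the substrates together. Take the rate of making left-handed product as proportional to [reagent], [free catalyst] and [left-handed substrate].

Start with the flask at 20% conversion, the mark. There 6.00 mM of reagent is used, so the pool of reagent is 3.00 mM. At fixed conversion, each extra mM charged adds one mM to that pool, so the order in reagent is the charge over [reagent], here 3.00. Let impurity remove catalyst one for one. That leaves 187 µM of free catalyst in the flask, an order in catalyst of 1.44 and a doubling factor of 2.44.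

Now object: the pool also holds dormant form. Test this on cedar. Its left-handed product approaches the plateau at 0.131 s⁻¹ up to 10.0 s, then at 0.0705 s⁻¹ up to 40.0 s. Object again: left-handed substrate fell too, to 0.759 of its earlier mean. Divide that out. Read the remaining slowing as dormant form: that puts 0.711 of the pool as reagent once relaxed, a rough reading given the scatter.

Alder already shows 18.5% of left-handed product at 10.0 s, so put the mark near or before that reading, and guess the leak into dormant form has gone 0.5 of the way. Call the part of the pool held as dormant form at the mark the dormant share, 14.4%.

Go round again. [reagent] at the mark becomes 2.57 mM, and the order in reagent 3.51. Assume more catalyst reaches the mark sooner, and let the share scale inversely with active catalyst. The order in catalyst becomes 1.69, and the doubling factor 2.69.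

The forecast gave 3 (2.2 to 4), 1.4 (1.1 to 1.6) and 2.4 (2 to 2.7), noting that “a dormant pool adds uncertainty”.

The flask gives 3.6, 1.7 and 2.75.

    reagent + free catalyst + right-handed substrate → free catalyst + right-handed product (k = 28600 L² mol⁻² s⁻¹)
    reagent + free catalyst + left-handed substrate → free catalyst + left-handed product (k = 89800 L² mol⁻² s⁻¹)
    reagent ⇌ dormant form (K = 0.580, k = 0.0304 s⁻¹)
    free catalyst + impurity → spent catalyst (k = 7.56 × 10⁵ L mol⁻¹ s⁻¹)

The flask reaches the mark at 0.0711 min, earlier than the 0.139 min relaxation half-life of reagent and dormant form by that step alone, the partway picture behind the dormant share of 14.4%. Read through the same rule, the order of 3.6 gives an estimate of 2.49 mM of reagent at the mark, a dormant share of 17.1%.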